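**Plan**
The oxolane (O1, aryl-bearing C2/C5, methyl-bearing C3/C4) lies on a C2 axis through O1 and the midpoint of C3–C4. Cutting C3–C4, C2–O1 and C5–O1 therefore frees O1 and leaves two identical (E)-propenylarenes, each made of ring B, the C7–C8 side chain and ring A.
Each half is cut again at the ring B O–C8 ether bond and at the C7–ring A bond. This leads back to (E)-isoeugenol 1, ethyl (S)-lactate 2 and 4-bromo-1,2-dimethoxybenzene 3, and O1 comes from water 4.
Forward, the chain is completed first (ether bond, aryl ketone, carbinol, acetate). The oxolane, the only ring made, then closes in one anodic operation from two halves and water, and methanolysis ends the route.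
C8 comes from lactate by Mitsunobu inversion and C7 from a Felkin–Anh reduction next to C8. C3/C4 come from the anti head-to-head union of two (E)-alkenes and C2/C5 from the two C–O captures, which are only partly biased, so the enantiopure side chains are used to separate the oxolane diastereomers.

Key step: step 6

Remark: trans-isoeugenol of high isomeric purity is assumed, and the cathode of the undivided cell is taken to reduce protons only, so the key step balances as two halves + H2O → oxolane + H2.

Step 1
Reactants: 1 (E)-isoeugenol; 2 ethyl (S)-lactate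
Product: 5 ethyl (2R)-2-{2-methoxy-4-[(E)-prop-1-enyl]phenoxy}propanoate
Conditions: PPh3, DIAD (premixed, 0 °C), then 2 and 1, THF, 0 °C to rt
Reagents that add atoms: none
Why: Mitsunobu etherification, in which the phenoxide displaces the phosphonium-activated lactate oxygen by SN2 with inversion, so that the (S)-carbinol carbon becomes C8 with R configuration; premixing consumes the azodicarboxylate before it can meet the electron-rich propenyl group.

Step 2
Reactants: 5 ethyl (2R)-2-{2-methoxy-4-[(E)-prop-1-enyl]phenoxy}propanoate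
Product: 6 (2R)-N-methoxy-2-{2-methoxy-4-[(E)-prop-1-enyl]phenoxy}-N-methylpropanamide
Conditions: MeNH(OMe)·HCl, i-PrMgCl, THF, −20 °C
Reagents that add atoms: N,O-dimethylhydroxylamine hydrochloride, CNOC.Cl
Why: Weinreb amide formation by direct aminolysis of the ester with the chloromagnesium amide, which is fast at −20 °C and too weakly basic to enolise the α-aryloxy centre C8.

Step 3
Reactants: 6 (2R)-N-methoxy-2-{2-methoxy-4-[(E)-prop-1-enyl]phenoxy}-N-methylpropanamide; 3 4-bromo-1,2-dimethoxybenzene
Product: 8 (2R)-1-(3,4-dimethoxyphenyl)-2-{2-methoxy-4-[(E)-prop-1-enyl]phenoxy}propan-1-one, via 3,4-dimethoxyphenylmagnesium bromide 7 (not isolated)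
Conditions: 3, Mg, THF, 40 °C; then 6, THF, −10 °C; aq. NH4Cl
Reagents that add atoms: none
Why: Weinreb ketone synthesis: the aryl Grignard reagent adds once because the magnesium-chelated tetrahedral adduct survives until the quench, and the low temperature and short contact time spare C8 and the propenyl group.

Step 4
Reactants: 8 (2R)-1-(3,4-dimethoxyphenyl)-2-{2-methoxy-4-[(E)-prop-1-enyl]phenoxy}propan-1-one
Product: 9 (1R,2R)-1-(3,4-dimethoxyphenyl)-2-{2-methoxy-4-[(E)-prop-1-enyl]phenoxy}propan-1-ol (threo)
Conditions: Bu4NBH4, CH2Cl2/MeOH 4:1, −78 to −40 °C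
Reagents that add atoms: none
Why: Polar Felkin–Anh reduction: with no chelating metal cation present the aryloxy group stands perpendicular to the carbonyl plane and hydride enters anti to it, which sets C7 as R (threo to C8), the sense known for α-aryloxypropiophenones with quaternary ammonium borohydrides; the minor erythro isomer is removed by chromatography.

Step 5
Reactants: 9 (1R,2R)-1-(3,4-dimethoxyphenyl)-2-{2-methoxy-4-[(E)-prop-1-enyl]phenoxy}propan-1-ol
Product: 10 (1R,2R)-1-(3,4-dimethoxyphenyl)-2-{2-methoxy-4-[(E)-prop-1-enyl]phenoxy}propyl acetate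
Conditions: Ac2O, pyridine, 4-(dimethylamino)pyridine (cat.), CH2Cl2, 0 °C to rt
Reagents that add atoms: acetic anhydride, CC(=O)OC(C)=O
Why: Nucleophile-catalysed acetylation of the secondary benzylic alcohol, which touches no stereocentre, makes ring A a poorer donor and blocks the C7–C8 fragmentation that free benzylic alcohols of this type undergo on one-electron oxidation.

Step 6
Reactants: 10 (1R,2R)-1-(3,4-dimethoxyphenyl)-2-{2-methoxy-4-[(E)-prop-1-enyl]phenoxy}propyl acetate (two molecules); 4 water
Product: 11 manassantin A diacetate [(2S,3R,4R,5S)-3,4-dimethyl-2,5-diaryloxolane with both C7 hydroxyls acetylated]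
Conditions: carbon-felt anode, Pt cathode, undivided cell, +1.1 V vs Ag/AgCl, (4-BrC6H4)3N (10 mol %), LiClO4 (0.1 M), 2,6-lutidine (2 equiv), 10 (0.1 M), MeCN/H2O 19:1, −20 °C, stopped near 0.9 F/mol; silica gel, then preparative HPLC
Reagents that add atoms: water (compound 4), O
Why: Proposed new method: the anodically regenerated aminium ion takes one electron from the propenyl-guaiacyl π system of ring B, the radical cation bonds through its β-carbon to the β-carbon of a second molecule of 10 (C3–C4), water 4 opens the resulting long-bond cyclobutane radical cation at one benzylic carbon (C2–O1), the remaining benzylic radical gives up a second electron, and the new hydroxyl adds to the para-oxygen-stabilised cation (C5–O1). The closest known reaction type is the anodic or photoredox radical-cation dimerisation of anethole- and isoeugenol-type (E)-propenylarenes in wet solvent to 2,5-diaryl-3,4-dimethyltetrahydrofurans, which is established for this bond set but not as a route to a single stereoisomer or for a monomer of this size. The oxolane closes in the 5-exo-trig mode, the hydroxyl oxygen attacking C5 of the exocyclic C5=ring B bond of the quinone-methide-like cation. C3 and C4 are fixed in the C–C bond formation by the anti head-to-head approach of two (E)-alkenes (the approach that also gives all-trans cyclobutane dimers), which sets the methyls trans; C2 is fixed by backside entry of water relative to the one-electron C2···C5 bond, a net anti addition across the (E)-alkene that places aryl and methyl cis; C5 is fixed in the ring closure, where avoidance of a 2,5-cis pair of large aryl groups must outweigh allylic 1,3-strain in the cation, which favours the 4,5-trans epimer. The step needs oxidation at ring B only, β,β regiochemistry, trans methyls, cis C–O bonds at both ends and the (3R,4R) sense: the acetates, the para-oxygen and the (E)-geometry of 10 secure the first three, whereas the closure at C5 and the absolute sense are not secured by the remote C7/C8 centres, so 11 may well be a minor component that has to be separated from its oxolane diastereomers, which the enantiopure side chains allow on achiral phases. The mediator caps the oxidising power below what ring A and the product need, and lutidine and low temperature keep the acid-labile cis,trans,cis ring from epimerising.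

Step 7
Reactants: 11 manassantin A diacetate
Product: 12 manassantin A
Conditions: K2CO3 (0.2 equiv), MeOH/THF, 0 °C to rt
Reagents that add atoms: none
Why: Zemplén-type transesterification of the two secondary acetates under catalytic mild base, conditions under which the acid-sensitive oxolane, the aryl ethers and all eight stereocentres are stable.

**Compound list**
1 | (E)-isoeugenol | C/C=C/c1ccc(O)c(OC)c1 | starting material
2 | ethyl (S)-lactate | CCOC(=O)[C@H](C)O | starting material
3 | 4-bromo-1,2-dimethoxybenzene | COc1ccc(Br)cc1OC | starting material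
4 | water | O | starting material
5 | ethyl (2R)-2-{2-methoxy-4-[(E)-prop-1-enyl]phenoxy}propanoate | CCOC(=O)[C@@H](C)Oc1ccc(/C=C/C)cc1OC | intermediate
6 | (2R)-N-methoxy-2-{2-methoxy-4-[(E)-prop-1-enyl]phenoxy}-N-methylpropanamide | CON(C)C(=O)[C@@H](C)Oc1ccc(/C=C/C)cc1OC | intermediate
7 | 3,4-dimethoxyphenylmagnesium bromide (not isolated) | COc1ccc([Mg]Br)cc1OC | intermediate
8 | (2R)-1-(3,4-dimethoxyphenyl)-2-{2-methoxy-4-[(E)-prop-1-enyl]phenoxy}propan-1-one | COc1ccc(C(=O)[C@@H](C)Oc2ccc(/C=C/C)cc2OC)cc1OC | intermediate
9 | (1R,2R)-1-(3,4-dimethoxyphenyl)-2-{2-methoxy-4-[(E)-prop-1-enyl]phenoxy}propan-1-ol | COc1ccc([C@@H](O)[C@@H](C)Oc2ccc(/C=C/C)cc2OC)cc1OC | intermediate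
10 | (1R,2R)-1-(3,4-dimethoxyphenyl)-2-{2-methoxy-4-[(E)-prop-1-enyl]phenoxy}propyl acetate | COc1ccc([C@@H](OC(C)=O)[C@@H](C)Oc2ccc(/C=C/C)cc2OC)cc1OC | intermediate
11 | manassantin A diacetate | COc1ccc([C@@H](OC(C)=O)[C@@H](C)Oc2ccc([C@H]3O[C@H](c4ccc(O[C@H](C)[C@H](OC(C)=O)c5ccc(OC)c(OC)c5)c(OC)c4)[C@H](C)[C@H]3C)cc2OC)cc1OC | intermediate
12 | manassantin A | COc1ccc([C@@H](O)[C@@H](C)Oc2ccc([C@H]3O[C@H](c4ccc(O[C@H](C)[C@H](O)c5ccc(OC)c(OC)c5)c(OC)c4)[C@H](C)[C@H]3C)cc2OC)cc1OC | target

Total step count: 7 (the Grignard reagent 7 is made and used within step 3).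
Longest linear sequence: 7 steps, from 1 or 2 to 12.

**Steps most likely to fail**

1. Step 6 (carries the label).
- The hydroxyl may close onto the second benzylic cation through the conformer of lowest allylic strain, which builds 4,5-trans rings.
- Both faces may be used equally in the C3–C4 union.
- The cis,trans,cis ring may epimerise through anodically formed acid.
- The benzylic ether positions of the product may be oxidised further.
- The monomer radical cation may be hydrated before it dimerises.
- A covalent link between the two C7 oxygens would not help. The aryl axes of a 2,5-trans oxolane point almost in opposite directions, so a short link would favour 2,5-cis rings.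

Fallback (known chemistry): the oxolane is built first by stepwise, reagent-controlled reactions, and the side chains are attached afterwards with the chemistry of steps 1 to 4. It sets out from 2 and 7, draws the core from commercial 4-(benzyloxy)-3-methoxybenzaldehyde, and returns at 12. Brown syn-crotylation of the aldehyde with the (Z)-crotyl-B(Ipc)2 reagent made from cis-but-2-ene (n-BuLi, KOt-Bu), (−)-Ipc2BOMe and BF3·OEt2 should give syn homoallylic alcohol F1. Hydroboration–oxidation (9-borabicyclo[3.3.1]nonane, then H2O2, NaOH) gives 1,4-diol F2, and oxidative lactonisation (PhI(OAc)2, catalytic 2,2,6,6-tetramethylpiperidin-1-oxyl) gives 4,5-cis lactone F3. Enolate methylation (LiN(SiMe3)2, MeI, −78 °C) anti to the C4 methyl gives dimethyl lactone F4, i-Bu2AlH gives lactol F5, and PhSO2H with CaCl2 gives 2-(phenylsulfonyl)oxolane F6. Arylzinc bromide F7 is made from commercial 1-(benzyloxy)-4-bromo-2-methoxybenzene (Mg, LiCl, ZnBr2, THF). It adds to the oxocarbenium ion released from F6 with the aryl group entering cis to the neighbouring methyl, the known outcome for this ring pattern, and gives cis,trans,cis bis(benzyl ether) F8. Hydrogenolysis (H2, palladium on carbon) frees bisphenol F9. Double Mitsunobu reaction with 2 gives bis(lactate ether) F10, and MeNH(OMe)·HCl with i-PrMgCl gives bis(Weinreb amide) F11. Addition of 7 gives diketone F12, and Bu4NBH4 reduction of both ketones leads to 12.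

2. Step 4. Facial selectivity may be poor. Hydrogen bonding by methanol or adventitious cations can hold the carbonyl and the aryloxy/methoxy oxygens in a chelate-like array that opposes the Felkin–Anh mode. Fallback: the selectivity is reversed on purpose and corrected by inversion, setting out from 8 and returning at 9. Chelation-controlled reduction (Zn(BH4)2, Et2O, −20 °C) should give erythro alcohol F13. Mitsunobu inversion at C7 with 4-nitrobenzoic acid (PPh3, DIAD, toluene) gives threo 4-nitrobenzoate F14, and methanolysis (K2CO3, MeOH) gives 9.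

3. Step 3. Configuration at C8 may erode through enolisation of amide 6 or of ketone 8 in the basic organomagnesium medium, the more so if addition is slow. Fallback: the aryl ether bond is made last, so that no α-aryloxy carbonyl compound meets a Grignard reagent. It sets out from 2 and returns at 8. Aminolysis of 2 (MeNH(OMe)·HCl, i-PrMgCl) gives hydroxy Weinreb amide F15, excess 7 gives (S)-α-hydroxy ketone F16, and TsCl in pyridine gives (S)-tosylate F17. SN2 displacement by 1 (K2CO3, MeCN, rt) with inversion then gives 8.

**Further compounds**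
F1 | step 6 | (1S,2R)-1-[4-(benzyloxy)-3-methoxyphenyl]-2-methylbut-3-en-1-ol | O[C@H](c1ccc(OCc2ccccc2)c(OC)c1)[C@H](C)C=C
F2 | step 6 | (1S,2R)-1-[4-(benzyloxy)-3-methoxyphenyl]-2-methylbutane-1,4-diol | O[C@H](c1ccc(OCc2ccccc2)c(OC)c1)[C@H](C)CCO
F3 | step 6 | (4R,5S)-5-[4-(benzyloxy)-3-methoxyphenyl]-4-methyloxolan-2-one | O=C1O[C@H](c2ccc(OCc3ccccc3)c(OC)c2)[C@H](C)C1
F4 | step 6 | (3R,4R,5S)-5-[4-(benzyloxy)-3-methoxyphenyl]-3,4-dimethyloxolan-2-one | O=C1O[C@H](c2ccc(OCc3ccccc3)c(OC)c2)[C@H](C)[C@H]1C
F5 | step 6 | (3R,4R,5S)-5-[4-(benzyloxy)-3-methoxyphenyl]-3,4-dimethyloxolan-2-ol (anomers) | OC1O[C@H](c2ccc(OCc3ccccc3)c(OC)c2)[C@H](C)[C@H]1C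
F6 | step 6 | (2S,3R,4R)-2-[4-(benzyloxy)-3-methoxyphenyl]-3,4-dimethyl-5-(phenylsulfonyl)oxolane (anomers) | O=S(=O)(c1ccccc1)C1O[C@H](c2ccc(OCc3ccccc3)c(OC)c2)[C@H](C)[C@H]1C
F7 | step 6 | [4-(benzyloxy)-3-methoxyphenyl]zinc bromide | COc1cc([Zn]Br)ccc1OCc1ccccc1
F8 | step 6 | (2S,3R,4R,5S)-2,5-bis[4-(benzyloxy)-3-methoxyphenyl]-3,4-dimethyloxolane | COc1cc([C@H]2O[C@H](c3ccc(OCc4ccccc4)c(OC)c3)[C@H](C)[C@H]2C)ccc1OCc1ccccc1
F9 | step 6 | 4,4'-[(2S,3R,4R,5S)-3,4-dimethyloxolane-2,5-diyl]bis(2-methoxyphenol) | COc1cc([C@H]2O[C@H](c3ccc(O)c(OC)c3)[C@H](C)[C@H]2C)ccc1O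
F10 | step 6 | diethyl (2R,2'R)-2,2'-{[(2S,3R,4R,5S)-3,4-dimethyloxolane-2,5-diyl]bis[(2-methoxy-4,1-phenylene)oxy]}dipropanoate | CCOC(=O)[C@@H](C)Oc1ccc([C@H]2O[C@H](c3ccc(O[C@H](C)C(=O)OCC)c(OC)c3)[C@H](C)[C@H]2C)cc1OC
F11 | step 6 | corresponding (2R,2'R)-bis(N-methoxy-N-methylpropanamide) | CON(C)C(=O)[C@@H](C)Oc1ccc([C@H]2O[C@H](c3ccc(O[C@H](C)C(=O)N(C)OC)c(OC)c3)[C@H](C)[C@H]2C)cc1OC
F12 | step 6 | (2R,2'R)-2,2'-{[(2S,3R,4R,5S)-3,4-dimethyloxolane-2,5-diyl]bis[(2-methoxy-4,1-phenylene)oxy]}bis[1-(3,4-dimethoxyphenyl)propan-1-one] | COc1ccc(C(=O)[C@@H](C)Oc2ccc([C@H]3O[C@H](c4ccc(O[C@H](C)C(=O)c5ccc(OC)c(OC)c5)c(OC)c4)[C@H](C)[C@H]3C)cc2OC)cc1OC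
F13 | step 4 | (1S,2R)-1-(3,4-dimethoxyphenyl)-2-{2-methoxy-4-[(E)-prop-1-enyl]phenoxy}propan-1-ol (erythro) | COc1ccc([C@H](O)[C@@H](C)Oc2ccc(/C=C/C)cc2OC)cc1OC
F14 | step 4 | (1R,2R)-1-(3,4-dimethoxyphenyl)-2-{2-methoxy-4-[(E)-prop-1-enyl]phenoxy}propyl 4-nitrobenzoate | COc1ccc([C@@H](OC(=O)c3ccc([N+](=O)[O-])cc3)[C@@H](C)Oc2ccc(/C=C/C)cc2OC)cc1OC
F15 | step 3 | (2S)-2-hydroxy-N-methoxy-N-methylpropanamide | CON(C)C(=O)[C@H](C)O
F16 | step 3 | (2S)-1-(3,4-dimethoxyphenyl)-2-hydroxypropan-1-one | COc1ccc(C(=O)[C@H](C)O)cc1OC
F17 | step 3 | (2S)-1-(3,4-dimethoxyphenyl)-1-oxopropan-2-yl 4-methylbenzenesulfonate | COc1ccc(C(=O)[C@H](C)OS(=O)(=O)c2ccc(C)cc2)cc1OC
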